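In the first minutes of theta, beta and eta, starting material has three ways forward that matter here: it meets reagent and becomes intermediate A (the capture step), it turns unaided into side product (the side step), or it meets protic impurity and becomes quenched substrate (the quench).

all flasks: protic impurity 6.50 mM
- theta: starting material 0.13 M; reagent 0.104 M (fed, over 30.0 h); time 30 h; a stirred flask in which reagent is dosed at a steady rate over 30.0 h without added volume, worked up at 30 h
- epsilon: starting material 0.13 M; reagent 0.104 M; one stirred flow tank at steady state, fed with the mixture as stated, mean residence time 30 h
- beta: starting material 0.13 M (fed, over 30.0 h); reagent 0.104 M; time 30 h; a stirred flask in which starting material is dosed at a steady rate over 30.0 h without added volume, worked up at 30 h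
- eta: starting material 0.13 M; reagent 0.104 M; time 30 h; a closed flask charged with all of it at once and left for 30 h

* order of the set-ups by the share of target in all that became target or side product, at the outlet or at the end, highest first (theta / epsilon / beta / eta)
* share of target in all that became target or side product, at the outlet or at the end, theta
* share of target in all that became target or side product, at the outlet or at the end, epsilon
* share of target in all that became target or side product, at the outlet or at the end, beta
* share of target in all that became target or side product, at the outlet or at the end, eta

- the stated concentrations are those of everything mixed, before any reaction; amounts are the same in each set-up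
- the feed brings no volume worth counting
- run time (theta): 30 h

    starting material + reagent → intermediate A (k1 = 0.70 L mol⁻¹ min⁻¹)
    starting material → side product (k2 = 0.0045 min⁻¹)
    intermediate A → target (k3 = 1.6 × 10⁻⁴ min⁻¹)
    intermediate A ⇌ intermediate B (K4 = 2.6, k4 = 0.012 min⁻¹)
    starting material + protic impurity → quenched substrate (k5 = 0.55 L mol⁻¹ min⁻¹)
    starting material → decomposition product (k6 = 2.9 × 10⁻⁶ min⁻¹)

The quench runs at 0.00358 min⁻¹ on the charged protic impurity, a little below the side step's 0.0045 min⁻¹, but that impurity amounts to 5.00% of the starting-material charge. The ratio r of the capture rate to the side rate is a selectivity factor, and at early times it depends on the reagent level met. In theta, reagent is taken up as it enters at f = 0.003467 M h⁻¹, so it stands where capture on the charge equals the feed.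

- theta: reagent met 0.635 mM, r = 0.0988
- beta: reagent met 0.104 M, r = 16.2
- eta: reagent met 0.104 M, r = 16.2

In the theta row the side step outruns the feed ten times over. The beta and eta rows favour capture and are equal at the start, so early times do not separate them. The tank has no early time, and this reckoning does not reach it.

The theta row can be integrated. In theta, protic impurity is taken up first, its lifetime of 14.0 min being shorter than the 222 min of the side step, so about 0.123 M of starting material remains, called a. With k the side-step constant, the starting-material concentration s obeys ds/dt = −ks − f, and s reaches zero at the starvation time t* = ln(1 + ka/f)/k, the moment the feed finds no partner, here 8.75 h. On this reckoning theta captures f·t* = 0.0303 M and loses 0.0932 M as side product, 71.7% of the charge. With 27.8% of the captured pool as intermediate A, over a mean age of 25.6 h, target comes to 0.002073 M, so this reckoning gives theta a share of 2.18%.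

The forecast gave 2.5% for theta, 17.2% for epsilon, 24% for beta and 26.5% for eta, in the order eta > beta > epsilon > theta, holding that “slow reagent dosing starves it and sends most to side product”. Its theta share stands above this reckoning.

The simulation gives 1.78%, 17.2%, 20.2% and 26.5% respectively, in the order eta > beta > epsilon > theta.

In theta the starvation time of 8.75 h is shorter than the dosing time of 30.0 h; at 15.0 h starting material stands at 0.00698% of its charge, and at the end 76.0% of the reagent charge remains, with side product at 75.7% against the 71.7% reckoned. For the neighbour flask, like theta but with 0.42 M of reagent, the same formula gives t* = 4.51 h and side product at 46.4% of the charge, and that flask holds 52.6%.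

Its constants are those of an exercise; the rest is arithmetic.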